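The runs were generated by integration with constants of no real substance, and the scatter is random.

Count the chains first.

| flask | free monomer | transfer agent | initiator | remark | time |
|---|---|---|---|---|---|
| amber | 0.065 M | 0.50 mM | 5 mol% | run made earlier |  |
| grey | 0.12 M | 0.50 mM | 5 mol% | run made earlier |  |
| theta | 0.050 M | 0.500 mM | 5 mol% |  | 20 h |
| alpha | 0.10 M | 0.500 mM | 5 mol% |  | 20 h |

- amber (time / h: monomer in chains / %, free monomer / %): 1.33: 6.4, 93.3; 4.00: 16.0, 83.9; 8.00: 29.5, 70.1; 10.0: 34.7, 64.8; 15.0: 46.2, 52.6; 20.0: 55.8, 42.5
- grey (time / h: monomer in chains / %, free monomer / %): 3.00: 22.2, 77.8; 6.00: 38.2, 60.6; 10.0: 54.0, 44.1; 12.0: 60.7, 37.6; 15.0: 69.3, 28.7; 20.0: 80.0, 20.8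

(readings scatter by 0.5 percentage points)

- the average divides the monomer in chains by the number of chains begun, living and dead together
- the numbers in the tables scatter with a standard deviation of 0.5 percentage points
- the earlier runs do not show the number of chains; that part of a forecast is a guess

- which of the two ends with the longer chains by the average number of monomer units in a chain (chains begun, living or dead) ("neither" if they lie within 10%) (theta / alpha / neither)
- average number of monomer units in a chain (chains begun, living or dead) at the end, theta
- average number of monomer units in a chain (chains begun, living or dead) at the end, alpha

The average length is monomer in chains divided by chains begun. The tables never show chains, but the pace of the free monomer hints at them. I take the natural logarithm of charged over remaining free monomer and divide by the time, which gives a pseudo-first-order constant. I then divide that by the charged [initiator], as one divides a rate by the number of sites. The last amber reading gives 13.2 L mol⁻¹ h⁻¹ and the last grey reading 13.1 L mol⁻¹ h⁻¹, although the grey run holds about twice the [initiator]. The first amber reading is also faster than the last, so I assume that each initiator begins one chain within the first hours.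

The number of chains begun is then the loading times the charged free monomer, and one over the loading gives 20.0. This is the length ceiling, the monomer units available per chain begun. The length is the ceiling times the fraction of free monomer in chains. At the last amber reading, monomer in chains and free monomer sum to 98.3%, so I count what has reacted as in chains. With the mean constant 13.1 L mol⁻¹ h⁻¹, I reckon that fraction at 48.1% for theta and 73.1% for alpha. My lengths are therefore 9.62 for theta and 14.6 for alpha.

The forecast also names alpha, but it gives 30 for theta (17 to 48) and 68 for alpha (35 to 148). It counts 0.500 mM of chains from the transfer agent and assumes that “about 10–15% of initiator yields chains”. I count every initiator and no separate chains from the transfer agent, so my lengths are lower.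

The flasks give alpha as the longer, with 9.19 for theta and 14.4 for alpha.

    free monomer + initiator → living end + monomer in chains (k = 15.0 L mol⁻¹ h⁻¹)
    free monomer + living end → monomer in chains + living end, rate k2*[living end]*[free monomer] (k = 14.0 L mol⁻¹ h⁻¹)
    living end + transfer agent → dead chain (kL = 50.0 L mol⁻¹ h⁻¹)
    free monomer → uncatalysed product (k = 0.00150 h⁻¹)

In theta at 20.0 h, [living end] 0.00206 M and [dead chain] 4.36 × 10⁻⁴ M add up to 2.50 mM, which matches the initiator charge of 2.50 mM, with 0% of the initiator left. The ceiling times the 45.9% in chains gives 9.19. A neighbouring flask, theta with 0.20 M of free monomer at the same initiator loading, has the same ceiling. My constant puts 92.8% of its free monomer into chains, which gives a length of 18.6, and that flask gives 18.5.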